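The data stem from a simulated flask from invented constants; the scatter is artificial.

The late end of a flask is where the west run is asked, at 33 min, so we want a measure of late progress that can be carried from run to run.

| flask | starting material | partner | target | time |
|---|---|---|---|---|
| south-east | 120 mM | 360 mM |  |  |
| south | 120 mM | 360 mM | 36.0 mM |  |
| north | 120 mM | 720 mM |  |  |
| north-east | 360 mM | 360 mM |  |  |
| west | 120 mM | 1700 mM |  | 33 min |

| south-east run: time / min | south-east run: [target] / mM | south run: time / min | south run: [target] / mM | north run: time / min | north run: [target] / mM | north-east run: time / min | north-east run: [target] / mM |
|---|---|---|---|---|---|---|---|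
| 1.3 | 1.4 | 1.3 | 36.0 | 1.3 | 1.3 | 1.3 | 1.6 |
| 2.5 | 3.0 | 2.5 | 39.0 | 2.5 | 3.8 | 2.5 | 6.6 |
| 4.8 | 7.4 | 4.8 | 43.5 | 4.8 | 10.8 | 4.8 | 19.7 |
| 9.1 | 19.1 | 9.1 | 55.6 | 9.1 | 26.5 | 9.1 | 43.5 |
| 17 | 38.3 | 17 | 74.0 | 17 | 52.9 | 17 | 81.3 |
| 33 | 64.9 | 33 | 101.1 | 33 | 83.9 | 33 | 130.8 |

(readings scatter by 0.4 mM)

- Overall: starting material + partner -> target.
- Constant volume, constant temperature.
- A reading of a species includes what of it is bound.
- "The second partner" is partner.
- An order is taken over about fifteen percent of the charge, up and down.

- how the opening rate goes with [partner] round the charge of the south-east run: the exponent of the rate at two percent of starting material gone to target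
- how the opening rate goes with [starting material] round the charge of the south-east run: the exponent of the rate at two percent of starting material gone to target (one fixed amount of target, the same in the runs compared)
- target in the west run at 33 min, as a share of the starting material charged

Here is our own reckoning, told in fractions of the charge of starting material, which in the west run is the limiting reagent, since it is charged at less than the partner.

1. First instants. The south-east run has turned 1.17% of its charge at 1.3 min. Between its first two readings its pace, as a fraction of the charge, reads 0.0111 min⁻¹.

2. Middle. Between 4.8 min and 9.1 min the pace of the same run reads 0.0227 min⁻¹, about twice the opening pace, so the south-east run starts slowly and then gathers speed. At 33 min the south run, net of its added target, differs from the south-east run by 0.200 mM, less than the scatter.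

3. End. Now we go to logarithms. We call the decade count the number of powers of ten by which the unturned fraction has fallen. The decade rate is the rise of that count per minute between the last two readings. It is 0.0107 min⁻¹ in the south-east run and 0.0168 min⁻¹ in the north run, which has 2.00 times the partner. The late exponent in partner is therefore 0.654.

4. West. The north run stands at 0.522 decades at 33 min. The west run has 2.36 times its partner, which is 0.373 of a decade. Assuming the exponent holds, the count becomes 0.915 decades, and the west share is 87.8%. We commit to that share and reckon no opening exponents of our own.

5. Forecast. It gives 0.42 and 0.65 for the opening exponents and 82% for the west run, reached by what it calls “A double-reciprocal extrapolation”. Its share is lower than ours.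

    starting material ⇌ intermediate + by-product (0.1596 min⁻¹, 2.352 L mol⁻¹ min⁻¹)
    intermediate + partner → target (1.056 L mol⁻¹ min⁻¹)
    partner + by-product ⇌ reagent-by-product salt, settled at all times (20.50 L mol⁻¹)
    2 partner ⇌ idle reagent dimer, settled at all times (61.90 L mol⁻¹)

The flask gives 0.34 and 0.58, the first lower than the forecast's, and 85.3% for the west run, which is 0.834 decades and a north-to-west exponent of 0.546, lower than our 0.654. At the start of the west run, as starting material began shedding by-product and intermediate, 6.66% of the partner charged stood free and the rest sat in idle reagent dimer, against 13.9% free at the start of the south-east run. Carried forward from 17 min, the south-east decade rate puts the target made in the south-east run at half of the charge at 29.5 min, and the target made in the south run came to half of its starting material charged at 29.3 min.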